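**Strategy.** Flavone ring A of the target carries C5–OH, C6–aryl and C7–OH in a row next to C8–H, and its C4a=C8a edge belongs to pyranone ring C. Ring A is therefore made last, by a Danheiser benzannulation. A diazoacetyl group on a 2-aryl-4-pyranone supplies C5 and C8. The adjacent pyranone C=C supplies C4a/C8a. An 8-(ethoxyethynyl)coumarin supplies C6/C7 together with the biaryl bond. One operation forms four C–C bonds, closes ring A and fixes the 6-aryl (not 8-aryl) constitution. The precursors are diazoketone 10 and ynol ether 17, each three steps from bulk chemicals. Global dealkylation with BBr3 finishes the synthesis.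

Key step: step 7

Assumption: the target SMILES gives no axial descriptor, so the tetra-ortho-oxygenated biaryl axis is formed without control and the racemic (or freely rotating) compound is taken as the target.

Step 1
Reactants: 1 4'-methoxyacetophenone; 2 ethyl acetate
Product: 3 1-(4-methoxyphenyl)butane-1,3-dione
Conditions: NaH (2 equiv), EtOAc (3 equiv), THF, 0 °C → reflux; then 1 M HCl
Reagents that add atoms: none
Why: Crossed Claisen condensation, in which the ketone enolate is acylated by ethyl acetate and irreversible deprotonation of the β-diketone pulls the equilibrium to 3.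

Step 2
Reactants: 3 1-(4-methoxyphenyl)butane-1,3-dione; 4 diethyl oxalate
Product: 7 6-(4-methoxyphenyl)-4-oxo-4H-pyran-2-carboxylic acid, via triketo ester 5 (not isolated), via ethyl pyranonecarboxylate 6 (not isolated)
Conditions: NaOEt (2.5 equiv), (CO2Et)2 (1.2 equiv), EtOH, 0 → 60 °C; then conc. HCl–AcOH, 100 °C
Reagents that add atoms: water, O
Why: Claisen condensation of the chelidonic acid type, in which excess ethoxide lets the diketone react through its terminal methyl (only that adduct is held as a stable dienolate), triketo ester 5 can cyclodehydrate in hot acid only to the six-membered 4-pyranone 6, and the ester is hydrolysed in the same pot while the anisyl ether survives HCl.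

Step 3
Reactants: 7 6-(4-methoxyphenyl)-4-oxo-4H-pyran-2-carboxylic acid
Product: 10 2-(2-diazoacetyl)-6-(4-methoxyphenyl)-4H-pyran-4-one, via acid chloride 8 (not isolated), via silyl diazoketone 9 (not isolated)
Conditions: SOCl2, cat. DMF, toluene, 70 °C, evaporate; then Me3SiCHN2 (1.5 equiv), Et3N (1.2 equiv), THF–MeCN 1:1, 0 °C, dark; aqueous work-up, SiO2
Reagents that add atoms: trimethylsilyldiazomethane, C[Si](C)(C)C=[N+]=[N-]; thionyl chloride, O=S(Cl)Cl (its chlorine stays only in 8)
Why: Arndt–Eistert-type acylation of a diazoalkane, in which the acid chloride (no α-hydrogen) acylates trimethylsilyldiazomethane much faster than the quasi-aromatic pyranone C=C can undergo dipolar cycloaddition, Et3N takes up HCl so that no chloromethyl ketone forms, and the C-silyl group of 9 is lost on contact with water and silica.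

Step 4
Reactants: 11 umbelliferone (7-hydroxycoumarin)
Product: 12 7-hydroxy-8-iodocoumarin
Conditions: I2 (1.0 equiv) in aq. KI added slowly, 20% aq. NH3, rt; then dilute H2SO4
Reagents that add atoms: iodine, [I][I]
Why: Electrophilic aromatic iodination of the phenolate, in which C8 (ortho to O7 and flanked by the ring oxygen) is the most nucleophilic carbon of the umbelliferone anion, the same site taken in its formylation and aminomethylation, and one equivalent of iodine limits over-iodination.

Step 5
Reactants: 12 7-hydroxy-8-iodocoumarin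
Product: 13 8-iodo-7-methoxycoumarin
Conditions: MeI (1.5 equiv), K2CO3, acetone, reflux
Reagents that add atoms: iodomethane, IC
Why: Williamson O-methylation of the acidic phenol, with methyl chosen because the ethyl ether brought in by the ynol ether already requires BBr3 at the end, so its removal costs no extra step.

Step 6
Reactants: 13 8-iodo-7-methoxycoumarin; 14 ethoxyacetylene
Product: 17 8-(ethoxyethynyl)-7-methoxycoumarin, via lithium ethoxyacetylide 15 (not isolated), via ethoxyethynylzinc chloride 16 (not isolated)
Conditions: 14 (1.6 equiv), n-BuLi (1.5 equiv), THF, −78 °C; ZnCl2 (1.6 equiv), → 0 °C; then 13, Pd(PPh3)4 (5 mol %), rt; pH 7 buffer, Et3N-deactivated SiO2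
Reagents that add atoms: n-butyllithium, [Li]CCCC (its lithium stays only in 15); ZnCl2, Cl[Zn]Cl (zinc and chlorine stay only in 16)
Why: Negishi coupling of an alkoxyethynylzinc chloride with an iodoarene, in which zerovalent palladium inserts into the C8–I bond, the slim alkynyl group transfers despite the two ortho oxygens, and the zinc acetylide is too mild to attack the lactone.

Step 7
Reactants: 10 2-(2-diazoacetyl)-6-(4-methoxyphenyl)-4H-pyran-4-one; 17 8-(ethoxyethynyl)-7-methoxycoumarin
Product: 22 7-ethoxy-5-hydroxy-6-(7-methoxy-2-oxo-2H-chromen-8-yl)-2-(4-methoxyphenyl)-4H-chromen-4-one, via pyranonylketene 18 (not isolated), via cyclobutenone 19 (not isolated), via dienylketene 20 (not isolated), via cyclohexadienone 21 (not isolated)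
Conditions: hν (420–440 nm LED), 10 (1.3 equiv) added over 6 h to 17, degassed ClCH2CH2Cl (0.02 M), 20 °C; then dark, 80 °C
Reagents that add atoms: none
Why: Selective excitation of the long-wavelength tail of the diazoketone expels N2 and triggers the Wolff rearrangement, in which pyranone C2 migrates to the diazo carbon (flavone C8–C8a) to give ketene 18, and this adds by [2+2] cycloaddition to the electron-rich triple bond of 17 (C5–C6 and C7–C8) to give cyclobutenone 19. On warming, 19 opens by reversible conrotatory four-electron cleavage of the former ketene C–C bond to dienylketene 20, ring A is closed by disrotatory six-electron electrocyclisation of the ketene carbon onto pyranone C3–H (C4a–C5), and enolisation of the β-diketone-like 21 gives the chelated 5-hydroxyl. This is the Danheiser benzannulation in its diazoketone form, established for vinyl, aryl and heteroaryl diazomethyl ketones with alkynyl ethers. Regioselectivity is needed in the [2+2] step and comes from the oxygen-polarised alkyne, whose aryl-bearing carbon is the nucleophilic end and bonds to the ketene carbonyl carbon, so the coumarinyl group ends at C6 between OH and OEt; the closure itself has no alternative, because pyranone C2 has only C3 and the ring oxygen as neighbours. Chemoselectivity rests on the wavelength (17, 19 and 22 should be transparent above about 400 nm, which spares the coumarin from [2+2] photodimerisation and the pyranone from photoisomerisation), on slow addition of 10 against ketene self-reaction, and on the ketene preferring the ynol ether over the electron-poor coumarin C3=C4 bond. No lasting stereocentre arises, since C4 of 19 and C4a of 21 vanish on aromatisation and the biaryl axis forms without control.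

Step 8
Reactants: 22 7-ethoxy-5-hydroxy-6-(7-methoxy-2-oxo-2H-chromen-8-yl)-2-(4-methoxyphenyl)-4H-chromen-4-one
Product: 23 5,7-dihydroxy-6-(7-hydroxy-2-oxo-2H-chromen-8-yl)-2-(4-hydroxyphenyl)-4H-chromen-4-one
Conditions: BBr3 (10 equiv), CH2Cl2, −78 °C → rt; then MeOH, H2O
Reagents that add atoms: none
Why: Lewis-acid cleavage of aryl alkyl ethers with BBr3 removes the ethyl and both methyl groups at once, leaves the lactone and pyranone intact, and by staying anhydrous and cold avoids the hot-acid opening and reclosure of ring C (Wessely–Moser rearrangement) that would move the aryl group from C6 to C8.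

**Compound list**
1 | 4'-methoxyacetophenone | COc1ccc(cc1)C(C)=O | starting material
2 | ethyl acetate | CCOC(C)=O | starting material
3 | 1-(4-methoxyphenyl)butane-1,3-dione | COc1ccc(cc1)C(=O)CC(C)=O | intermediate
4 | diethyl oxalate | CCOC(=O)C(=O)OCC | starting material
5 | ethyl 6-(4-methoxyphenyl)-2,4,6-trioxohexanoate | CCOC(=O)C(=O)CC(=O)CC(=O)c1ccc(OC)cc1 | intermediate
6 | ethyl 6-(4-methoxyphenyl)-4-oxo-4H-pyran-2-carboxylate | CCOC(=O)c1cc(=O)cc(o1)-c1ccc(OC)cc1 | intermediate
7 | 6-(4-methoxyphenyl)-4-oxo-4H-pyran-2-carboxylic acid | OC(=O)c1cc(=O)cc(o1)-c1ccc(OC)cc1 | intermediate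
8 | 6-(4-methoxyphenyl)-4-oxo-4H-pyran-2-carbonyl chloride | ClC(=O)c1cc(=O)cc(o1)-c1ccc(OC)cc1 | intermediate
9 | 2-[2-diazo-2-(trimethylsilyl)acetyl]-6-(4-methoxyphenyl)-4H-pyran-4-one | COc1ccc(cc1)-c1cc(=O)cc(o1)C(=O)C(=[N+]=[N-])[Si](C)(C)C | intermediate
10 | 2-(2-diazoacetyl)-6-(4-methoxyphenyl)-4H-pyran-4-one | COc1ccc(cc1)-c1cc(=O)cc(o1)C(=O)C=[N+]=[N-] | intermediate
11 | umbelliferone | O=c1ccc2ccc(O)cc2o1 | starting material
12 | 7-hydroxy-8-iodocoumarin | Oc1ccc2ccc(=O)oc2c1I | intermediate
13 | 8-iodo-7-methoxycoumarin | COc1ccc2ccc(=O)oc2c1I | intermediate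
14 | ethoxyacetylene | CCOC#C | starting material
15 | lithium ethoxyacetylide | CCOC#C[Li] | intermediate
16 | ethoxyethynylzinc chloride | CCOC#C[Zn]Cl | intermediate
17 | 8-(ethoxyethynyl)-7-methoxycoumarin | CCOC#Cc1c(OC)ccc2ccc(=O)oc12 | intermediate
18 | 2-[6-(4-methoxyphenyl)-4-oxo-4H-pyran-2-yl]ethen-1-one (ketene) | O=C=Cc1cc(=O)cc(o1)-c1ccc(OC)cc1 | intermediate
19 | 3-ethoxy-2-(7-methoxy-2-oxochromen-8-yl)-4-[6-(4-methoxyphenyl)-4-oxopyran-2-yl]cyclobut-2-en-1-one (racemic) | CCOC1=C(C(=O)C1c1cc(=O)cc(o1)-c1ccc(OC)cc1)c1c(OC)ccc2ccc(=O)oc12 | intermediate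
20 | (3E)-3-ethoxy-2-(7-methoxy-2-oxochromen-8-yl)-4-[6-(4-methoxyphenyl)-4-oxopyran-2-yl]buta-1,3-dien-1-one (pyranonyl cis to the ketene-bearing carbon) | O=C=C(c1c(OC)ccc2ccc(=O)oc12)/C(OCC)=C\c1cc(=O)cc(o1)-c1ccc(OC)cc1 | intermediate
21 | 7-ethoxy-6-(7-methoxy-2-oxochromen-8-yl)-2-(4-methoxyphenyl)-4aH-chromene-4,5-dione (racemic) | CCOC1=C(c2c(OC)ccc3ccc(=O)oc23)C(=O)C2C(=C1)OC(=CC2=O)c1ccc(OC)cc1 | intermediate
22 | 7-ethoxy-5-hydroxy-6-(7-methoxy-2-oxo-2H-chromen-8-yl)-2-(4-methoxyphenyl)-4H-chromen-4-one | CCOc1cc2oc(-c3ccc(OC)cc3)cc(=O)c2c(O)c1-c1c(OC)ccc2ccc(=O)oc12 | intermediate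
23 | 5,7-dihydroxy-6-(7-hydroxy-2-oxo-2H-chromen-8-yl)-2-(4-hydroxyphenyl)-4H-chromen-4-one | O=c1ccc2ccc(O)c(-c3c(O)cc4oc(-c5ccc(O)cc5)cc(=O)c4c3O)c2o1 | target

**Total step count:** 8. **Longest linear sequence:** 5 steps (1, 2, 3, 7, 8 or 4, 5, 6, 7, 8).

**Steps most likely to fail**

Step 7. The ketene may be lost by dimerisation or by attack on unreacted diazoketone before it meets the hindered alkyne. Stray absorption may still excite the coumarin. The last electrocyclisation may stall because it interrupts the pyranone conjugation. The fallback replaces ring construction by biaryl cross-coupling; it sets out from iodide 13 and returns at target 23.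
- Commercial apigenin 7,4'-dimethyl ether F1 is iodinated next to the chelated hydroxyl with benzyltrimethylammonium dichloroiodate and CaCO3 in CH2Cl2–MeOH to 5-hydroxy-6-iodo-7,4'-dimethoxyflavone F2.
- O-Methylation (Me2SO4, K2CO3, acetone) gives 6-iodo-5,7,4'-trimethoxyflavone F3.
- Miyaura borylation (B2pin2, PdCl2(dppf), KOAc, dioxane, 90 °C) gives the flavone-6-boronic pinacol ester F4.
- Suzuki–Miyaura coupling of F4 with 13 (Pd(OAc)2, SPhos, K3PO4, toluene–H2O, 100 °C) gives the tetramethyl ether of the target F5.
- BBr3 under the conditions of step 8 converts F5 into 23.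

Step 6. Oxidative addition into the doubly ortho-substituted iodide may be slow. The acid-sensitive ynol ether may also be hydrated or oligomerised by zinc halides or on silica. The fallback uses an isolated, neutral alkynyl donor in place of the zinc reagent made in the flask; it sets out from 14 and returns at 17. Lithium acetylide 15, made from 14 as before, is quenched with Bu3SnCl to give distillable tributyl(ethoxyethynyl)stannane F6. F6 is joined to 13 by Stille coupling (Pd2(dba)3, tri(2-furyl)phosphine, toluene, 60 °C) in the absence of Lewis-acidic salts and residual base.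

Step 3. Dipolar cycloaddition of the diazoalkane across the acyl-activated pyranone C2=C3 bond may compete with acylation, and protodesilylation may be incomplete. The fallback uses no diazoalkane and installs the diazo group by diazo transfer; it sets out from acid chloride 8 and returns at 10.
- Negishi acylation of 8 (MeZnCl, Pd(PPh3)4, THF, 0 °C) gives 2-acetyl-6-(4-methoxyphenyl)-4H-pyran-4-one F7.
- The only enolisable position of F7 is trifluoroacetylated (LiN(SiMe3)2, THF, −78 °C; CF3CO2CH2CF3) to the trifluoromethyl β-diketone F8.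
- Detrifluoroacetylative diazo transfer (MsN3, Et3N, H2O, MeCN, rt) delivers 10.

**Further compounds**
F1 | step 7 | 5-hydroxy-7-methoxy-2-(4-methoxyphenyl)-4H-chromen-4-one | COc1ccc(cc1)-c1cc(=O)c2c(O)cc(OC)cc2o1
F2 | step 7 | 5-hydroxy-6-iodo-7-methoxy-2-(4-methoxyphenyl)-4H-chromen-4-one | COc1ccc(cc1)-c1cc(=O)c2c(O)c(I)c(OC)cc2o1
F3 | step 7 | 6-iodo-5,7-dimethoxy-2-(4-methoxyphenyl)-4H-chromen-4-one | COc1ccc(cc1)-c1cc(=O)c2c(OC)c(I)c(OC)cc2o1
F4 | step 7 | 5,7-dimethoxy-2-(4-methoxyphenyl)-6-(4,4,5,5-tetramethyl-1,3,2-dioxaborolan-2-yl)-4H-chromen-4-one | COc1ccc(cc1)-c1cc(=O)c2c(OC)c(B3OC(C)(C)C(C)(C)O3)c(OC)cc2o1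
F5 | step 7 | 5,7-dimethoxy-6-(7-methoxy-2-oxo-2H-chromen-8-yl)-2-(4-methoxyphenyl)-4H-chromen-4-one | COc1ccc(cc1)-c1cc(=O)c2c(OC)c(c(OC)cc2o1)-c1c(OC)ccc2ccc(=O)oc12
F6 | step 6 | tributyl(ethoxyethynyl)stannane | CCCC[Sn](CCCC)(CCCC)C#COCC
F7 | step 3 | 2-acetyl-6-(4-methoxyphenyl)-4H-pyran-4-one | CC(=O)c1cc(=O)cc(o1)-c1ccc(OC)cc1
F8 | step 3 | 4,4,4-trifluoro-1-[6-(4-methoxyphenyl)-4-oxo-4H-pyran-2-yl]butane-1,3-dione | COc1ccc(cc1)-c1cc(=O)cc(o1)C(=O)CC(=O)C(F)(F)F
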